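**Strategy.** The decalin is cut at the ring-fusion bond C5–C10 and at C8–C9 (labdane numbering), so that rings A and B arise together from an acyclic triene. The feature exploited is that quaternary C10 and C5 (next to the gem-dimethyl carbon C4) are linked by the four-carbon chain C1–C4, which can tether a C5=C6–C7=C8 diene to a C9=C10 dienophile. A Me2AlCl-promoted intramolecular Diels–Alder reaction of an (E)-3-methylenoyl oxazolidinone carrying a 6-silyloxy diene forms both bonds, both rings and the C5, C9 and C10 stereocentres in one operation. The precursor is a linear imide with a Z silyl dienol ether and a C17 silyl ether.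

Key step: step 9

Remark: atom labels follow labdane numbering; the target is (5S,9R,10S,13S)-labd-7-ene-15,17-diyl diacetate; the carbinol centres of 7, 11, 12 and 29 and C8 of 18 are transient, so 7, 11 and 12 are carried as racemates. The E enoyl unit is built by a geometry-retaining cross-coupling, because olefination of a methyl ketone would give E/Z mixtures that end up as C9 epimers.

**Step 1**
Reactants: 1 2,2-dimethylpent-4-enal
Product: 3 3,3-dimethylhex-5-enal, via methyl enol ether 2 (not isolated)
Conditions: MeOCH2PPh3Cl, KOtBu, THF, 0 °C to rt; then 2 M aq. HCl, 40 °C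
Reagents that add atoms: (methoxymethyl)triphenylphosphonium chloride COC[P+](c1ccccc1)(c1ccccc1)c1ccccc1.[Cl-]; water O
Why: Wittig methoxymethylenation of the neopentyl aldehyde and acid hydrolysis of the enol ether is a standard one-carbon homologation (adds C6), and the remote terminal alkene is inert to both stages.

**Step 2**
Reactants: 3 3,3-dimethylhex-5-enal; 4 tert-butyldimethyl(prop-2-yn-1-yloxy)silane
Product: 7 rac-(2E)-1-[(tert-butyldimethylsilyl)oxy]-6,6-dimethylnona-2,8-dien-4-ol, via alkenylzirconocene chloride 5 (not isolated), via alkenyl(methyl)zinc reagent 6 (not isolated)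
Conditions: 4, Cp2Zr(H)Cl, CH2Cl2, rt; Me2Zn, −65 °C; then 3, 0 °C; aq. NH4Cl
Reagents that add atoms: none
Why: syn-hydrozirconation of the terminal alkyne, zirconium-to-zinc transmetalation and 1,2-addition of the (E)-alkenylzinc to the aldehyde should give the E allylic alcohol (C6–C7 bond); the new carbinol centre is racemic and is oxidised away in step 6.

**Step 3**
Reactants: 8 ethyl acetoacetate
Product: 9 ethyl (2E)-3-{[(trifluoromethyl)sulfonyl]oxy}but-2-enoate
Conditions: Tf2O, aq. Me4NOH, hexanes, 5 °C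
Reagents that add atoms: trifluoromethanesulfonic anhydride O=S(=O)(OS(=O)(=O)C(F)(F)F)C(F)(F)F
Why: O-triflation of the non-chelated tetramethylammonium enolate of the β-keto ester, whose extended geometry places the triflate trans to the ester, should give the E enol triflate; any Z isomer is removed by chromatography before coupling.

**Step 4**
Reactants: 7 rac-(2E)-1-[(tert-butyldimethylsilyl)oxy]-6,6-dimethylnona-2,8-dien-4-ol; 9 ethyl (2E)-3-{[(trifluoromethyl)sulfonyl]oxy}but-2-enoate
Product: 11 ethyl (2E,10E)-12-[(tert-butyldimethylsilyl)oxy]-9-hydroxy-3,7,7-trimethyldodeca-2,10-dienoate, via bis-9-BBN adduct 10 (not isolated)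
Conditions: 9-BBN (2.2 equiv), THF, 0 °C to rt; then 9, PdCl2(dppf) (5 mol %), Ph3As, aq. K3PO4, DMF, rt
Reagents that add atoms: none
Why: anti-Markovnikov hydroboration of the monosubstituted alkene (the internal alkene is much slower; the free hydroxyl is masked as its borinate) and B-alkyl Suzuki–Miyaura coupling form C1–C10 with retention of the triflate geometry, so the chain ends up trans to the ester (E).

**Step 5**
Reactants: 11 ethyl (2E,10E)-12-[(tert-butyldimethylsilyl)oxy]-9-hydroxy-3,7,7-trimethyldodeca-2,10-dienoate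
Product: 12 (2E,10E)-12-[(tert-butyldimethylsilyl)oxy]-9-hydroxy-3,7,7-trimethyldodeca-2,10-dienoic acid
Conditions: LiOH, THF/MeOH/H2O, 40 °C; then aq. HCl to pH 4, 0 °C
Reagents that add atoms: lithium hydroxide [Li+].[OH-]
Why: saponification of the ethyl ester, to which the primary TBS ether and both alkene geometries are stable.

**Step 6**
Reactants: 12 (2E,10E)-12-[(tert-butyldimethylsilyl)oxy]-9-hydroxy-3,7,7-trimethyldodeca-2,10-dienoic acid
Product: 13 (2E,10E)-12-[(tert-butyldimethylsilyl)oxy]-3,7,7-trimethyl-9-oxododeca-2,10-dienoic acid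
Conditions: Dess–Martin periodinane, CH2Cl2, 0 °C to rt
Reagents that add atoms: none
Why: Dess–Martin oxidation of the secondary allylic alcohol gives the E enone (C6 ketone) and tolerates the free acid and the silyl ether.

**Step 7**
Reactants: 13 (2E,10E)-12-[(tert-butyldimethylsilyl)oxy]-3,7,7-trimethyl-9-oxododeca-2,10-dienoic acid; 14 (S)-4-benzyl-2-oxazolidinone
Product: 16 (4S)-4-benzyl-3-[(2E,10E)-12-[(tert-butyldimethylsilyl)oxy]-3,7,7-trimethyl-9-oxododeca-2,10-dienoyl]-1,3-oxazolidin-2-one, via mixed pivalic anhydride 15 (not isolated)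
Conditions: PivCl, Et3N, THF, −20 °C; then 14, LiCl, −20 °C to rt
Reagents that add atoms: none
Why: N-acylation of the oxazolidinone through the pivaloyl mixed anhydride under LiCl/Et3N activation is the standard mild route to N-enoyl imides; attack occurs at the less hindered enoyl carbonyl and the enone is not touched.

**Step 8**
Reactants: 16 (4S)-4-benzyl-3-[(2E,10E)-12-[(tert-butyldimethylsilyl)oxy]-3,7,7-trimethyl-9-oxododeca-2,10-dienoyl]-1,3-oxazolidin-2-one
Product: 17 (4S)-4-benzyl-3-[(2E,8Z,10E)-9,12-bis[(tert-butyldimethylsilyl)oxy]-3,7,7-trimethyldodeca-2,8,10-trienoyl]-1,3-oxazolidin-2-one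
Conditions: TBSOTf, Et3N, CH2Cl2, −78 to −20 °C
Reagents that add atoms: tert-butyldimethylsilyl trifluoromethanesulfonate CC(C)(C)[Si](C)(C)OS(=O)(=O)C(F)(F)F
Why: soft enolisation of the enone (O-silylation, then kinetic deprotonation at C5 by Et3N) should give the cross-conjugated 2-silyloxy diene as the Z enol ether, which avoids allylic strain between quaternary C4 and the vinyl group; the less basic imide is not enolised at this temperature.

**Step 9**
Reactants: 17 (4S)-4-benzyl-3-[(2E,8Z,10E)-9,12-bis[(tert-butyldimethylsilyl)oxy]-3,7,7-trimethyldodeca-2,8,10-trienoyl]-1,3-oxazolidin-2-one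
Product: 18 N-[6,17-bis(tert-butyldimethylsilyloxy)-12,13,14,15,16-pentanorlabd-6-en-11-oyl]-(4S)-4-benzyl-oxazolidin-2-one (trans-fused; 5α-H, 8α-H, 9α-H, 10β-methyl)
Conditions: Me2AlCl (1.5 equiv), CH2Cl2, −78 to −30 °C; aq. potassium sodium tartrate
Reagents that add atoms: none
Why: More than one equivalent of Me2AlCl turns the imide into a cationic two-point aluminium chelate with the enoyl group locked s-cis; the silyl enol ether carbon C5 then adds to the β-carbon C10 and C8 bonds to C9, either in one highly asynchronous [4+2] event or as a Mukaiyama–Michael/Michael pair that returns the silyl enol ether at C6=C7. The closest known reaction type is the Lewis-acid-promoted asymmetric intramolecular Diels–Alder reaction of N-enoyl oxazolidinone trienes with a terminally activated dienophile. Ring B closes as the six-membered cycloadduct ring (6-endo if the C8–C9 bond forms second) and ring A as the six-membered ring spanned by the C1–C4 tether (6-exo at C10), the gem-dimethyl group at C4 favouring the folded conformer. C9 and C10 follow from the E dienophile (C11 cis to the C10 methyl) and from addition anti to the benzyl group of the chelated (S)-auxiliary; C5 follows from the endo, chair-tether transition state, which puts H5 trans to the C10 methyl; C8 follows from the E C7=C8 bond (C17 cis to C11) and is erased in step 17. The step needs endo and π-facial selectivity and bond formation at the crowded C5/C10 pair. These rest on the rigid chelate, on the defined E dienophile and Z enol ether geometries and on the matched polarity of nucleophilic C5 and electrophilic C10.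

**Step 10**
Reactants: 18 N-[6,17-bis(tert-butyldimethylsilyloxy)-12,13,14,15,16-pentanorlabd-6-en-11-oyl]-(4S)-4-benzyl-oxazolidin-2-one
Product: 19 6,17-bis(tert-butyldimethylsilyloxy)-12,13,14,15,16-pentanorlabd-6-en-11-ol
Conditions: LiBH4, MeOH (2 equiv), Et2O, 0 °C; aq. NaOH
Reagents that add atoms: none
Why: reductive cleavage of the N-acyl oxazolidinone by hydride attack at the lithium-activated exocyclic carbonyl should release the primary C11 alcohol and the auxiliary 14, the silyl ether and silyl enol ether being inert to borohydride.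

**Step 11**
Reactants: 19 6,17-bis(tert-butyldimethylsilyloxy)-12,13,14,15,16-pentanorlabd-6-en-11-ol
Product: 20 6,17-bis(tert-butyldimethylsilyloxy)-12,13,14,15,16-pentanorlabd-6-en-11-al
Conditions: Dess–Martin periodinane, pyridine, CH2Cl2, 0 °C
Reagents that add atoms: none
Why: buffered Dess–Martin oxidation is non-basic, so the α-stereocentre C9 and the acid-sensitive silyl enol ether should survive.

**Step 12**
Reactants: 21 (R)-2-methylbutane-1,4-diol
Product: 22 (2R)-2-methyl-4-[(triisopropylsilyl)oxy]butan-1-ol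
Conditions: TIPSCl (1.0 equiv), imidazole, CH2Cl2, −40 to 0 °C
Reagents that add atoms: chlorotriisopropylsilane CC(C)[Si](Cl)(C(C)C)C(C)C
Why: selective silylation, the bulky chloride reacting preferentially at the hydroxyl remote from the methyl branch (future C15) over the β-branched one; regioisomer and bis-ether are removed by chromatography and the stereocentre is untouched.

**Step 13**
Reactants: 22 (2R)-2-methyl-4-[(triisopropylsilyl)oxy]butan-1-ol
Product: 23 (R)-(4-iodo-3-methylbutoxy)triisopropylsilane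
Conditions: I2, PPh3, imidazole, CH2Cl2, 0 °C to rt
Reagents that add atoms: iodine II
Why: Appel-type iodination of the primary alcohol through its oxyphosphonium salt; the adjacent stereocentre is not involved.

**Step 14**
Reactants: 23 (R)-(4-iodo-3-methylbutoxy)triisopropylsilane
Product: 24 [(2R)-2-methyl-4-(triisopropylsilyloxy)butyl]triphenylphosphonium iodide
Conditions: PPh3, MeCN, 85 °C (sealed tube)
Reagents that add atoms: triphenylphosphine c1ccc(cc1)P(c1ccccc1)c1ccccc1
Why: SN2 quaternisation of triphenylphosphine by the primary iodide, slow because of β-branching but standard on heating.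

**Step 15**
Reactants: 20 6,17-bis(tert-butyldimethylsilyloxy)-12,13,14,15,16-pentanorlabd-6-en-11-al; 24 [(2R)-2-methyl-4-(triisopropylsilyloxy)butyl]triphenylphosphonium iodide
Product: 26 (11Z)-6,17-bis(tert-butyldimethylsilyloxy)-15-(triisopropylsilyloxy)labda-6,11-diene, via phosphonium ylide 25 (not isolated)
Conditions: 24, NaN(SiMe3)2, THF, −78 to 0 °C; then 20, −78 °C to rt
Reagents that add atoms: none
Why: Wittig olefination with the non-stabilised ylide forms C11=C12 (Z expected, geometry irrelevant) and brings in C13 with the configuration of 21; the ylide is made with no excess base and the aldehyde added cold to limit enolisation at C9.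

**Step 16**
Reactants: 26 (11Z)-6,17-bis(tert-butyldimethylsilyloxy)-15-(triisopropylsilyloxy)labda-6,11-diene
Product: 27 6,17-bis(tert-butyldimethylsilyloxy)-15-(triisopropylsilyloxy)labd-6-ene
Conditions: 2-nitrobenzenesulfonylhydrazide (excess, in portions), Et3N, CH2Cl2, rt
Reagents that add atoms: none
Why: diimide reduction (concerted syn hydrogen transfer) saturates the 1,2-disubstituted alkene but not the electron-rich trisubstituted silyl enol ether, and touches no stereocentre.

**Step 17**
Reactants: 27 6,17-bis(tert-butyldimethylsilyloxy)-15-(triisopropylsilyloxy)labd-6-ene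
Product: 28 17-(tert-butyldimethylsilyloxy)-15-(triisopropylsilyloxy)labd-7-en-6-one
Conditions: Pd(OAc)2 (1.2 equiv), MeCN, 40 °C
Reagents that add atoms: none
Why: Saegusa–Ito oxidation, in which the palladium enolate at C7 loses the syn α-hydrogen at C8 by β-hydride elimination, gives the C7=C8 enone and erases the C8 centre, while C5 (now α to the ketone) keeps the more stable trans ring fusion.

**Step 18**
Reactants: 28 17-(tert-butyldimethylsilyloxy)-15-(triisopropylsilyloxy)labd-7-en-6-one
Product: 29 17-(tert-butyldimethylsilyloxy)-15-(triisopropylsilyloxy)labd-7-en-6β-ol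
Conditions: NaBH4, CeCl3·7H2O, MeOH/THF, −40 to 0 °C
Reagents that add atoms: none
Why: Luche 1,2-reduction, hydride arriving from the α face away from the two axial methyl groups to give the 6β-alcohol; either epimer would serve because C6 becomes CH2.

**Step 19**
Reactants: 29 17-(tert-butyldimethylsilyloxy)-15-(triisopropylsilyloxy)labd-7-en-6β-ol
Product: 31 17-(tert-butyldimethylsilyloxy)-15-(triisopropylsilyloxy)labd-7-en-6β-yl methyl carbonate, via lithium alkoxide 30 (not isolated)
Conditions: n-BuLi, THF, −78 °C; then ClCO2Me, −78 to 0 °C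
Reagents that add atoms: methyl chloroformate COC(Cl)=O
Why: O-acylation of the preformed lithium alkoxide, chosen because the axial hydroxyl flanked by two axial methyl groups acylates slowly under amine catalysis.

**Step 20**
Reactants: 31 17-(tert-butyldimethylsilyloxy)-15-(triisopropylsilyloxy)labd-7-en-6β-yl methyl carbonate
Product: 32 17-(tert-butyldimethylsilyloxy)-15-(triisopropylsilyloxy)labd-7-ene
Conditions: Pd(PPh3)4 (10 mol %), THF, rt; then LiBHEt3, 0 °C to rt
Reagents that add atoms: none
Why: Tsuji–Trost-type ionisation of the allylic carbonate by zerovalent palladium (anti, from the open α face) gives the C6–C7–C8 π-allyl complex, and hydride is delivered to the less substituted terminus C6, which leaves the trisubstituted C7=C8 alkene in place.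

**Step 21**
Reactants: 32 17-(tert-butyldimethylsilyloxy)-15-(triisopropylsilyloxy)labd-7-ene
Product: 34 (5S,9R,10S,13S)-labd-7-ene-15,17-diyl diacetate (CNP0294037.1), via labd-7-ene-15,17-diol 33 (not isolated)
Conditions: Bu4NF, THF, rt; then Ac2O, Et3N, DMAP (cat.), rt
Reagents that add atoms: acetic anhydride CC(=O)OC(C)=O
Why: fluoride cleavage of both primary silyl ethers and DMAP-catalysed acetylation of the two primary hydroxyls in the same flask should give the diacetate without touching the alkene or any stereocentre.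

**Compound list**

1 | 2,2-dimethylpent-4-enal | C=CCC(C)(C)C=O | starting material
2 | 6-methoxy-4,4-dimethylhexa-1,5-diene (E/Z mixture) | COC=CC(C)(C)CC=C | intermediate
3 | 3,3-dimethylhex-5-enal | C=CCC(C)(C)CC=O | intermediate
4 | tert-butyldimethyl(prop-2-yn-1-yloxy)silane | C#CCO[Si](C)(C)C(C)(C)C | starting material
5 | chlorobis(cyclopentadienyl)[(E)-3-(tert-butyldimethylsilyloxy)prop-1-enyl]zirconium | CC(C)(C)[Si](C)(C)OC/C=C/[Zr](Cl)(C1C=CC=C1)C1C=CC=C1 | intermediate
6 | [(E)-3-(tert-butyldimethylsilyloxy)prop-1-enyl](methyl)zinc | C[Zn]/C=C/CO[Si](C)(C)C(C)(C)C | intermediate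
7 | rac-(2E)-1-[(tert-butyldimethylsilyl)oxy]-6,6-dimethylnona-2,8-dien-4-ol | C=CCC(C)(C)CC(O)/C=C/CO[Si](C)(C)C(C)(C)C | intermediate
8 | ethyl acetoacetate | CCOC(=O)CC(C)=O | starting material
9 | ethyl (2E)-3-{[(trifluoromethyl)sulfonyl]oxy}but-2-enoate | CCOC(=O)/C=C(C)/OS(=O)(=O)C(F)(F)F | intermediate
10 | B-alkyl-9-BBN adduct of 7 (O-borinate) | CC(C)(C)[Si](C)(C)OC/C=C/C(OB1C2CCCC1CCC2)CC(C)(C)CCCB1C2CCCC1CCC2 | intermediate
11 | ethyl (2E,10E)-12-[(tert-butyldimethylsilyl)oxy]-9-hydroxy-3,7,7-trimethyldodeca-2,10-dienoate (racemic) | CCOC(=O)/C=C(C)/CCCC(C)(C)CC(O)/C=C/CO[Si](C)(C)C(C)(C)C | intermediate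
12 | (2E,10E)-12-[(tert-butyldimethylsilyl)oxy]-9-hydroxy-3,7,7-trimethyldodeca-2,10-dienoic acid (racemic) | OC(=O)/C=C(C)/CCCC(C)(C)CC(O)/C=C/CO[Si](C)(C)C(C)(C)C | intermediate
13 | (2E,10E)-12-[(tert-butyldimethylsilyl)oxy]-3,7,7-trimethyl-9-oxododeca-2,10-dienoic acid | OC(=O)/C=C(C)/CCCC(C)(C)CC(=O)/C=C/CO[Si](C)(C)C(C)(C)C | intermediate
14 | (S)-4-benzyl-2-oxazolidinone | O=C1N[C@@H](Cc2ccccc2)CO1 | starting material
15 | mixed pivalic anhydride of 13 | CC(C)(C)C(=O)OC(=O)/C=C(C)/CCCC(C)(C)CC(=O)/C=C/CO[Si](C)(C)C(C)(C)C | intermediate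
16 | enone imide, (4S)-4-benzyl-3-[(2E,10E)-12-[(tert-butyldimethylsilyl)oxy]-3,7,7-trimethyl-9-oxododeca-2,10-dienoyl]-1,3-oxazolidin-2-one | O=C(/C=C(C)/CCCC(C)(C)CC(=O)/C=C/CO[Si](C)(C)C(C)(C)C)N1C(=O)OC[C@@H]1Cc1ccccc1 | intermediate
17 | triene imide (key-step precursor), (4S)-4-benzyl-3-[(2E,8Z,10E)-9,12-bis[(tert-butyldimethylsilyl)oxy]-3,7,7-trimethyldodeca-2,8,10-trienoyl]-1,3-oxazolidin-2-one | O=C(/C=C(C)/CCCC(C)(C)/C=C(O[Si](C)(C)C(C)(C)C)/C=C/CO[Si](C)(C)C(C)(C)C)N1C(=O)OC[C@@H]1Cc1ccccc1 | intermediate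
18 | trans-fused cycloadduct (key-step product), C11 imide on C9, C6=C7 silyl enol ether, 8β-CH2OTBS | O=C([C@H]1[C@@H](CO[Si](C)(C)C(C)(C)C)C=C(O[Si](C)(C)C(C)(C)C)[C@H]2C(C)(C)CCC[C@]12C)N3C(=O)OC[C@@H]3Cc4ccccc4 | intermediate
19 | 6,17-bis(tert-butyldimethylsilyloxy)-12,13,14,15,16-pentanorlabd-6-en-11-ol | OC[C@H]1[C@@H](CO[Si](C)(C)C(C)(C)C)C=C(O[Si](C)(C)C(C)(C)C)[C@H]2C(C)(C)CCC[C@]12C | intermediate
20 | 6,17-bis(tert-butyldimethylsilyloxy)-12,13,14,15,16-pentanorlabd-6-en-11-al | O=C[C@H]1[C@@H](CO[Si](C)(C)C(C)(C)C)C=C(O[Si](C)(C)C(C)(C)C)[C@H]2C(C)(C)CCC[C@]12C | intermediate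
21 | (R)-2-methylbutane-1,4-diol | OCC[C@@H](C)CO | starting material
22 | (2R)-2-methyl-4-[(triisopropylsilyl)oxy]butan-1-ol | CC(C)[Si](OCC[C@@H](C)CO)(C(C)C)C(C)C | intermediate
23 | (R)-(4-iodo-3-methylbutoxy)triisopropylsilane | CC(C)[Si](OCC[C@@H](C)CI)(C(C)C)C(C)C | intermediate
24 | [(2R)-2-methyl-4-(triisopropylsilyloxy)butyl]triphenylphosphonium iodide | CC(C)[Si](OCC[C@@H](C)C[P+](c1ccccc1)(c1ccccc1)c1ccccc1)(C(C)C)C(C)C.[I-] | intermediate
25 | ylide of 24 | CC(C)[Si](OCC[C@@H](C)C=P(c1ccccc1)(c1ccccc1)c1ccccc1)(C(C)C)C(C)C | intermediate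
26 | (11Z)-6,17-bis(tert-butyldimethylsilyloxy)-15-(triisopropylsilyloxy)labda-6,11-diene | CC(C)[Si](OCC[C@@H](C)/C=C\[C@H]1[C@@H](CO[Si](C)(C)C(C)(C)C)C=C(O[Si](C)(C)C(C)(C)C)[C@H]2C(C)(C)CCC[C@]12C)(C(C)C)C(C)C | intermediate
27 | 6,17-bis(tert-butyldimethylsilyloxy)-15-(triisopropylsilyloxy)labd-6-ene | CC(C)[Si](OCC[C@@H](C)CC[C@H]1[C@@H](CO[Si](C)(C)C(C)(C)C)C=C(O[Si](C)(C)C(C)(C)C)[C@H]2C(C)(C)CCC[C@]12C)(C(C)C)C(C)C | intermediate
28 | 17-(tert-butyldimethylsilyloxy)-15-(triisopropylsilyloxy)labd-7-en-6-one | CC(C)[Si](OCC[C@@H](C)CC[C@H]1C(CO[Si](C)(C)C(C)(C)C)=CC(=O)[C@H]2C(C)(C)CCC[C@]12C)(C(C)C)C(C)C | intermediate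
29 | 17-(tert-butyldimethylsilyloxy)-15-(triisopropylsilyloxy)labd-7-en-6β-ol | CC(C)[Si](OCC[C@@H](C)CC[C@H]1C(CO[Si](C)(C)C(C)(C)C)=C[C@@H](O)[C@H]2C(C)(C)CCC[C@]12C)(C(C)C)C(C)C | intermediate
30 | lithium alkoxide of 29 | CC(C)[Si](OCC[C@@H](C)CC[C@H]1C(CO[Si](C)(C)C(C)(C)C)=C[C@@H]([O-])[C@H]2C(C)(C)CCC[C@]12C)(C(C)C)C(C)C.[Li+] | intermediate
31 | 6β-methyl carbonate of 29 | CC(C)[Si](OCC[C@@H](C)CC[C@H]1C(CO[Si](C)(C)C(C)(C)C)=C[C@@H](OC(=O)OC)[C@H]2C(C)(C)CCC[C@]12C)(C(C)C)C(C)C | intermediate
32 | 17-(tert-butyldimethylsilyloxy)-15-(triisopropylsilyloxy)labd-7-ene | CC(C)[Si](OCC[C@@H](C)CC[C@H]1C(CO[Si](C)(C)C(C)(C)C)=CC[C@H]2C(C)(C)CCC[C@]12C)(C(C)C)C(C)C | intermediate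
33 | labd-7-ene-15,17-diol | OCC[C@@H](C)CC[C@H]1C(CO)=CC[C@H]2C(C)(C)CCC[C@]12C | intermediate
34 | (5S,9R,10S,13S)-labd-7-ene-15,17-diyl diacetate (CNP0294037.1) | CC(=O)OCC[C@@H](C)CC[C@H]1C(COC(C)=O)=CC[C@H]2C(C)(C)CCC[C@]12C | target

**Step count and risks**

Total steps: 21. Longest linear sequence: 17 steps (steps 1, 2, 4 to 11 and 15 to 21).

The three steps most likely to fail:

Step 9. The Lewis acid may strip the silyl dienol ether before bond formation, the reaction may stall after the first bond at the crowded C5–C10 pair, or facial control may be eroded if the chelate is incomplete. The fallback closes the rings under anionic conditions as an intramolecular double Michael reaction. It sets out from enone imide 16: LiN(SiMe3)2 in THF at −78 °C should form the cross-conjugated lithium dienolate at C5, which adds to C10; the imide enolate so formed adds to C8 of the regenerated enone to give the bicyclic lithium enolate F1, and TBSOTf added to the same flask silylates it on oxygen, which comes back to the route at cycloadduct 18.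

Step 15. Enolisation of the hindered aldehyde by the basic ylide may outrun olefination, causing low conversion or epimerisation at C9. The fallback makes the C11–C12 bond by carbonyl addition and removes the oxygen in a radical chain. It sets out from iodide 23 and aldehyde 20: t-BuLi (Et2O, −78 °C) converts 23 into the alkyllithium F2, anhydrous CeCl3 turns this into the weakly basic alkylcerium dichloride F3, and addition to 20 gives the C11 carbinol F4 (epimer mixture); NaH, CS2 and MeI give the S-methyl xanthate F5, and Barton–McCombie reduction (Bu3SnH, AIBN, toluene, 90 °C) comes back to the route at 27.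

Step 20. Hydride may attack the carbonate carbonyl faster than zerovalent palladium ionises the hindered axial C6–O bond, or delivery to C8 may compete. The fallback removes the oxygen through an allyl radical. It sets out from allylic alcohol 29: CBr4 and PPh3 (CH2Cl2, 0 °C) give the allylic bromide F6 (allylic isomers converge on one radical), and Bu3SnH with AIBN (benzene, 80 °C) reduces it through the C6–C7–C8 allyl radical, hydrogen being transferred to the less hindered C6 terminus, which comes back to the route at 32.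

**Further compounds**

F1 | step 9 | lithium enolate of the bicyclic C6 ketone (C6=C7 enolate, C11 imide) | O=C([C@H]1[C@@H](CO[Si](C)(C)C(C)(C)C)C=C([O-])[C@H]2C(C)(C)CCC[C@]12C)N3C(=O)OC[C@@H]3Cc4ccccc4.[Li+]
F2 | step 15 | [(2S)-2-methyl-4-(triisopropylsilyloxy)butyl]lithium | CC(C)[Si](OCC[C@@H](C)C[Li])(C(C)C)C(C)C
F3 | step 15 | [(2R)-2-methyl-4-(triisopropylsilyloxy)butyl]cerium dichloride | CC(C)[Si](OCC[C@@H](C)C[Ce](Cl)Cl)(C(C)C)C(C)C
F4 | step 15 | 6,17-bis(tert-butyldimethylsilyloxy)-15-(triisopropylsilyloxy)labd-6-en-11-ol (C11 epimers) | CC(C)[Si](OCC[C@@H](C)CC(O)[C@H]1[C@@H](CO[Si](C)(C)C(C)(C)C)C=C(O[Si](C)(C)C(C)(C)C)[C@H]2C(C)(C)CCC[C@]12C)(C(C)C)C(C)C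
F5 | step 15 | S-methyl xanthate of F4 | CC(C)[Si](OCC[C@@H](C)CC(OC(=S)SC)[C@H]1[C@@H](CO[Si](C)(C)C(C)(C)C)C=C(O[Si](C)(C)C(C)(C)C)[C@H]2C(C)(C)CCC[C@]12C)(C(C)C)C(C)C
F6 | step 20 | 6-bromo-17-(tert-butyldimethylsilyloxy)-15-(triisopropylsilyloxy)labd-7-ene (C6 epimers) | CC(C)[Si](OCC[C@@H](C)CC[C@H]1C(CO[Si](C)(C)C(C)(C)C)=CC(Br)[C@H]2C(C)(C)CCC[C@]12C)(C(C)C)C(C)C
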